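**Plan**

- The retrosynthesis cuts the pyrrole at C2–C3 and C4–C5. This gives methyl isocyanoacetate (C2, N1, C5 and the ester) and (E)-1-nitropentacos-1-ene (C3, C4 and the tricosyl chain).
- The ring pattern allows this: ester on C2, chain on C3, hydrogen on C4 and C5. C4 is unsubstituted because it is the carbon that loses the nitro group.
- The nitroalkene is cut at its C1=C2 bond into nitromethane and tetracosanal, which comes from commercial 1-tetracosanol.
- Forward order: the alcohol is oxidised, a Henry addition joins the C24 chain to the nitromethane carbon, water is eliminated, and the only ring is closed in the last step.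
- The target has no stereocentre. The racemic carbinol centre of the nitro alcohol and the E geometry of the nitroalkene are both erased on the way to the aromatic ring.

Key step: step 4

Assumption: the nitro alcohol, its mesylate and the two ring intermediates of the last step are handled as racemates or stereoisomer mixtures, because each of their sp3 centres is destroyed before the target is reached.

**Route**

Step 1
Reactants: 1 1-tetracosanol
Product: 2 tetracosanal
Conditions: IBX (1.5 equiv), EtOAc, 80 °C; filtered warm, used without storage
Reagents that add atoms: none
Why: IBX oxidation of a primary alcohol in hot ethyl acetate is a standard alcohol-to-aldehyde oxidation that should stop at the aldehyde, and the temperature keeps the waxy C24 alcohol in solution while the spent iodine reagent is filtered off.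

Step 2
Reactants: 2 tetracosanal; 3 nitromethane
Product: 4 1-nitropentacosan-2-ol (racemic)
Conditions: MeNO2 (10 equiv), KOtBu (0.1 equiv), THF/tBuOH 1:1, 0 °C to rt; AcOH quench
Reagents that add atoms: none
Why: The base-catalysed Henry (nitroaldol) addition of nitromethane to an unhindered aliphatic aldehyde is reliable when nitromethane is in large excess and the base is catalytic, which should hold back aldol self-condensation, and the new carbinol centre forms as a racemate that step 3 removes.

Step 3
Reactants: 4 1-nitropentacosan-2-ol
Product: 6 (E)-1-nitropentacos-1-ene, via 1-nitropentacosan-2-yl methanesulfonate 5 (not isolated)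
Conditions: MsCl (1.2 equiv), Et3N (2.5 equiv), CH2Cl2, 0 °C to rt; cold dilute HCl wash, short silica plug, stored cold
Reagents that add atoms: none
Why: Mesylation of the secondary alcohol followed in the same flask by E1cB elimination through the nitronate is the standard dehydration of a β-nitro alcohol and should give the conjugated E alkene as the thermodynamically preferred isomer.

Step 4
Reactants: 6 (E)-1-nitropentacos-1-ene; 7 methyl isocyanoacetate
Product: 10 methyl 3-tricosyl-1H-pyrrole-2-carboxylate, via methyl 4-nitro-3-tricosyl-3,4-dihydro-2H-pyrrole-2-carboxylate 8 (not isolated), via methyl 3-tricosyl-2H-pyrrole-2-carboxylate 9 (not isolated)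
Conditions: 7 (1.2 equiv), DBU (1.3 equiv), THF, 0 °C; 6 in THF added slowly; then rt
Reagents that add atoms: none
Why: DBU deprotonates 7, and the carbanion adds in Michael fashion to alkene carbon C2 of 6, the chain-bearing carbon, which forms the future C2–C3 bond of the pyrrole and leaves a nitronate. The nitronate carbon then attacks the isocyanide carbon in a 5-endo-dig closure that forms the C4–C5 bond, and protonation of the imidoyl anion gives nitropyrroline 8. Loss of nitrite from C4 gives 2H-pyrrole 9, and a proton shift from C2 to nitrogen aromatises it to 10; this is the Barton–Zard pyrrole synthesis, a long-established reaction of isocyanoacetates with nitroalkenes. The sp3 centres of 8 and 9 are transient, so no stereocontrol is needed. The selectivity required is regiochemical and is secured by the nitro group, which makes only the chain-bearing carbon electrophilic and so places the chain next to the ester and the leaving group on C4. Slow addition of 6 to a slight excess of the preformed carbanion keeps the concentration of free nitroalkene low, which should suppress base-induced oligomerisation, double-bond migration and a second Michael addition.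

**Compound list**

1 | 1-tetracosanol | CCCCCCCCCCCCCCCCCCCCCCCCO | starting material
2 | tetracosanal | CCCCCCCCCCCCCCCCCCCCCCCC=O | intermediate
3 | nitromethane | C[N+](=O)[O-] | starting material
4 | 1-nitropentacosan-2-ol (racemic) | CCCCCCCCCCCCCCCCCCCCCCCC(O)C[N+](=O)[O-] | intermediate
5 | 1-nitropentacosan-2-yl methanesulfonate (racemic, not isolated) | CCCCCCCCCCCCCCCCCCCCCCCC(OS(C)(=O)=O)C[N+](=O)[O-] | intermediate
6 | (E)-1-nitropentacos-1-ene | CCCCCCCCCCCCCCCCCCCCCCC/C=C/[N+](=O)[O-] | intermediate
7 | methyl isocyanoacetate | [C-]#[N+]CC(=O)OC | starting material
8 | methyl 4-nitro-3-tricosyl-3,4-dihydro-2H-pyrrole-2-carboxylate (stereoisomer mixture, not isolated) | CCCCCCCCCCCCCCCCCCCCCCCC1C(C(=O)OC)N=CC1[N+](=O)[O-] | intermediate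
9 | methyl 3-tricosyl-2H-pyrrole-2-carboxylate (racemic, not isolated) | CCCCCCCCCCCCCCCCCCCCCCCC1=CC=NC1C(=O)OC | intermediate
10 | methyl 3-tricosyl-1H-pyrrole-2-carboxylate | CCCCCCCCCCCCCCCCCCCCCCCc1cc[nH]c1C(=O)OC | target

**Step count and risks**

Total step count: 4. Longest linear sequence: 4 steps, from 1-tetracosanol 1 to target 10.

Steps most likely to fail, riskiest first:

1. Step 4. The amidine base may act on the nitroalkene faster than the carbanion adds to it. Double-bond migration to the allylic nitro isomer, anionic oligomerisation or a second Michael addition of the first adduct would then use up the electrophile before the ring closes. The fallback sets out from nitro alcohol 4. Acetylation (Ac2O, cat. H2SO4, CH2Cl2, 0 °C to rt) should give the stable ester 1-nitropentacosan-2-yl acetate F1. F1 and 7 are then treated with DBU (2.2 equiv) in THF at 0 °C to rt. The base eliminates acetic acid from F1 and releases the nitroalkene little by little in the presence of excess carbanion. The fallback comes back to the route at 6, now formed in the flask and consumed at once, and runs on through 8 and 9 to 10 in the same operation. This is the acetoxy-nitroalkane form of the Barton–Zard reaction.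

2. Step 3. Triethylamine may keep acting on the product after the elimination, moving the double bond out of conjugation or starting Michael oligomerisation with unreacted nitronate, and the nitroalkene may suffer further loss on silica. The fallback sets out from aldehyde 2 and avoids base in the step that makes the nitroalkene. Wittig methylenation (Ph3PCH3Br, KOtBu, THF, 0 °C to rt) should give pentacos-1-ene F2. Radical nitration of this terminal alkene with AgNO2 and TEMPO (4 Å molecular sieves, 1,2-dichloroethane, 70 °C) adds nitrogen dioxide at the terminal carbon, and TEMPO then removes a hydrogen atom. This should give the E nitroalkene, and the fallback comes back to the route at 6.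

3. Step 2. The nitroaldol addition is reversible, and the waxy enolisable aldehyde may stall at partial conversion or condense with itself under the alkoxide. The fallback sets out from aldehyde 2 and changes the activating group from nitro to sulfonyl. Horner–Wadsworth–Emmons olefination with diethyl (phenylsulfonyl)methylphosphonate (NaH, THF, 0 °C to rt) is irreversible and should give (E)-(pentacos-1-en-1-ylsulfonyl)benzene F3. F3 and 7 with KOtBu in THF (0 °C to rt) should then undergo the sulfone form of the isocyanoacetate annulation. The same C2–C3 and C4–C5 bonds form, benzenesulfinate leaves C4 in place of nitrite, and the fallback comes back to the route at 10.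

**Further compounds**

F1 | step 4 | 1-nitropentacosan-2-yl acetate (racemic) | CCCCCCCCCCCCCCCCCCCCCCCC(OC(C)=O)C[N+](=O)[O-]
F2 | step 3 | pentacos-1-ene | CCCCCCCCCCCCCCCCCCCCCCCC=C
F3 | step 2 | (E)-(pentacos-1-en-1-ylsulfonyl)benzene | CCCCCCCCCCCCCCCCCCCCCCC/C=C/S(=O)(=O)c1ccccc1
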